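The target is cut at the two bonds that flank its C8 oxygen on ring B: C10–CH3 and C9–C11. Both are made in one flask from a bicyclic C8 enone (C9=C10) that already holds H-5: Me2CuLi delivers the angular methyl to C10 on the face of H-5, and the resulting C8–C9 enolate is hydroxymethylated at C9 with formaldehyde, fixing C10 and C9 together. The enone precursor is the 3-silyloxy-4,4-dimethyl octalone obtained from 6-methoxy-2-tetralone by gem-dimethylation, asymmetric reduction and Birch reduction. C8 is then turned into the methyl carbinol, and C11 is joined as a sulfone carbanion to a farnesol-derived C12–C22 bromide.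

Key step: step 5

Remark on the chemistry: the SMILES is taken as written; it defines a cis-fused decalin, (5S,8R,9R,10S), with H-5, CH3-10, C-11 and CH3-8 on one face (called β below) and the C8 hydroxyl on the other (α).

Numbering: target numbering throughout (ring A: C1–C5 and C10; ring B: C5–C10; side chain C11–C22; C17 is used for the exocyclic carbon on C8).

Remark on the precursor: the silyl group is put on after the acid step, because a silyl ether cannot be relied on to survive the HCl hydrolysis. C3 is made R so that the silyloxy group is equatorial and trans to H-5. It relays chirality to C5 and later biases the cis-decalin towards the chair needed for the C8 epoxidation.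

Remark on the side chain: its terminus is carried as a silyl ether, not an enoate, because an enoate is at risk in the sodium amalgam step.

Step 1
Reactants: 1 6-methoxy-2-tetralone; 2 methyl iodide
Product: 3 6-methoxy-1,1-dimethyl-3,4-dihydronaphthalen-2(1H)-one
Conditions: NaH (2.3 equiv), MeI (2.6 equiv), THF, 0 °C → rt
Reagents that add atoms: methyl iodide, CI
Why: Twofold enolate C-alkylation; the benzylic, arene-conjugated C1 enolate forms first both times, so both methyl groups go to the carbon that becomes C4.

Step 2
Reactants: 3 6-methoxy-1,1-dimethyl-3,4-dihydronaphthalen-2(1H)-one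
Product: 4 (R)-6-methoxy-1,1-dimethyl-1,2,3,4-tetrahydronaphthalen-2-ol
Conditions: (S)-Me-CBS oxazaborolidine [(S)-1-methyl-3,3-diphenyltetrahydro-1H,3H-pyrrolo[1,2-c][1,3,2]oxazaborole] (10 mol%), BH3·SMe2, THF, −20 °C; MeOH
Reagents that add atoms: none
Why: Corey–Bakshi–Shibata reduction; the quaternary C1 is the large and C3H2 the small ketone substituent, so the (S)-catalyst–borane complex should deliver hydride to the face that gives the (R)-carbinol (future C3).

Step 3
Reactants: 4 (R)-6-methoxy-1,1-dimethyl-1,2,3,4-tetrahydronaphthalen-2-ol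
Product: 7 (4aS,6R)-6-hydroxy-5,5-dimethyl-4,4a,5,6,7,8-hexahydronaphthalen-2(3H)-one, via enol ether diene 5 (not isolated), via β,γ-enone 6 (not isolated)
Conditions: Li, NH3(l), t-BuOH, THF, −78 → −33 °C; evaporate NH3; 2 M aq. HCl, THF, rt → 40 °C; chromatography, minor C5 epimer returned to the acid
Reagents that add atoms: water, O
Why: Birch reduction (sp3 carbons at the unsubstituted C6 and C9, enol ether at C7=C8) is followed by enol-ether hydrolysis and acid-catalysed conjugation through the dienol; protonation at the γ-carbon C5 is reversible, so C5 should settle under thermodynamic control with H-5 axial and the C3 hydroxyl equatorial on chair ring A (OH trans to H-5, 5S).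

Step 4
Reactants: 7 (4aS,6R)-6-hydroxy-5,5-dimethyl-4,4a,5,6,7,8-hexahydronaphthalen-2(3H)-one
Product: 8 (4aS,6R)-6-(tert-butyldimethylsilyloxy)-5,5-dimethyl-4,4a,5,6,7,8-hexahydronaphthalen-2(3H)-one [(3R,5S)-3-silyloxy-4,4-dimethyl-Δ9(10)-octalin-8-one]
Conditions: TBSCl, imidazole, DMAP (cat.), DMF, 45 °C
Reagents that add atoms: tert-butyldimethylsilyl chloride, CC(C)(C)[Si](C)(C)Cl
Why: Silylation of the hindered secondary alcohol under non-enolising conditions, so C5 is not disturbed and no stereocentre is formed.

Step 5
Reactants: 8 (3R,5S)-3-silyloxy-4,4-dimethyl-Δ9(10)-octalin-8-one; 9 lithium dimethylcuprate; 10 formaldehyde (monomer)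
Product: 12 (3R,5S,9S,10S)-3-(tert-butyldimethylsilyloxy)-9-(hydroxymethyl)-4,4,10-trimethyldecalin-8-one (cis-fused; H-5, CH3-10 and C-11 all β), via lithium enolate 11 (not isolated)
Conditions: Me2CuLi (from CuBr·SMe2 and 2 MeLi), Et2O, −30 → 0 °C; then THF, −78 °C, CH2O gas (cracked paraformaldehyde); aq. NH4Cl, −78 °C
Reagents that add atoms: lithium dimethylcuprate, [Li+].C[Cu-]C; formaldehyde, C=O
Why: The cuprate forms a π-complex with C9=C10, oxidative addition gives a β-cuprio enolate of trivalent copper, and reductive elimination makes C10–CH3 and leaves the regiodefined C8–C9 lithium enolate 11, which then adds to monomeric formaldehyde at C9 (aldol addition). The closest known reaction type is conjugate addition of Me2CuLi to Δ1(9)-2-octalones, which gives cis-fused angular-methyl decalones, combined with trapping of the cuprate-derived enolate by formaldehyde; no ring is closed. C10 is controlled by ring A: the reagent must approach perpendicular to the enone plane, the α face is the axial direction of chair ring A and is blocked by the axial 4α-methyl group 1,3 to C10, so the methyl group should enter on the β face, cis to H-5. C9 is controlled by the cis ring fusion just formed: in either half-chair of enolate 11 the α face of C9 is covered by ring A (C1 or the C4 methyl group), so formaldehyde should come from the convex β face and C11 should end equatorial and cis to the C10 methyl group. The step needs 1,4- rather than 1,2-addition, which the soft cuprate secures, and a single C-hydroxymethylation without retro-aldol cleavage or dehydration, for which the low temperature, the excess of monomeric formaldehyde and the cold neutral quench are chosen. The equatorial 3α-silyloxy group only anchors the chair of ring A and does not take part.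

Step 6
Reactants: 12 cis-fused 9β-(hydroxymethyl) C8 ketone
Product: 13 3α-(tert-butyldimethylsilyloxy)-9β-(hydroxymethyl)-4,4,10β-trimethyl-8-methylene-5β-decalin
Conditions: Zn, CH2Br2, TiCl4, THF (reagent pre-formed at 0–5 °C); 12, CH2Cl2, 0 °C → rt
Reagents that add atoms: dibromomethane, BrCBr
Why: Takai–Lombardo methylenation; the non-basic zinc–titanium methylene reagent should convert the hindered, enolisable C8 ketone into the exocyclic alkene without epimerising C9 or causing retro-aldol cleavage or β-elimination, and it tolerates the free hydroxyl.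

Step 7
Reactants: 13 8-methylene C11 alcohol
Product: 14 C11 phenyl sulfide (9β-CH2SPh, C8=C17)
Conditions: PhSSPh, n-Bu3P, pyridine, rt → 50 °C
Reagents that add atoms: diphenyl disulfide, c1ccccc1SSc1ccccc1
Why: Nakagawa–Hata thioetherification; the alkoxyphosphonium ion of the primary C11 alcohol is displaced by thiophenolate (SN2), with no stereocentre involved.

Step 8
Reactants: 14 C11 phenyl sulfide
Product: 17 8α,17-epoxy C11 phenyl sulfone, via sulfoxide 15 (not isolated), via alkenyl sulfone 16 (not isolated)
Conditions: mCPBA (3.5 equiv), NaHCO3, CH2Cl2, 0 °C → rt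
Reagents that add atoms: 3-chloroperbenzoic acid, OOC(=O)c1cccc(Cl)c1
Why: Sulfide-to-sulfone oxidation followed by Prilezhaev epoxidation of the 1,1-disubstituted C8=C17 alkene; in the ring B chair that keeps C11 equatorial and the 3α-silyloxy group equatorial, the C10 methyl group is axial and 1,3 to C8, so it screens the β face and oxygen should enter from the α face.

Step 9
Reactants: 17 8α,17-epoxy C11 phenyl sulfone
Product: 18 8α-hydroxy-8β-methyl C11 phenyl sulfone (3α-OTBS, 5β-H, 9β-CH2SO2Ph, 10β-CH3)
Conditions: LiBHEt3, THF, 0 °C → rt; H2O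
Reagents that add atoms: none
Why: Hydride SN2 opening of the epoxide at its unsubstituted carbon C17 leaves the C8–O bond untouched, so the α-oxygen becomes the tertiary hydroxyl and C17 the β-methyl group (8R); sulfone and silyl ether are inert.

Step 10
Reactants: 19 (2E,6E)-farnesol
Product: 20 (2E,6E)-farnesyl acetate
Conditions: Ac2O, pyridine, DMAP (cat.), CH2Cl2, rt
Reagents that add atoms: acetic anhydride, CC(=O)OC(C)=O
Why: Acylation; the acetate protects the C1 hydroxyl and deactivates the neighbouring C2=C3 alkene towards the next oxidation.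

Step 11
Reactants: 20 (2E,6E)-farnesyl acetate
Product: 21 (2E,6E,10E)-12-hydroxy-3,7,11-trimethyldodeca-2,6,10-trien-1-yl acetate
Conditions: SeO2 (cat.), t-BuOOH, salicylic acid (cat.), CH2Cl2, rt, stopped at partial conversion
Reagents that add atoms: tert-butyl hydroperoxide, CC(C)(C)OO (oxygen relayed through selenium dioxide, O=[Se]=O)
Why: Catalytic Riley allylic oxidation (ene reaction, then [2,3]-sigmatropic shift), which selects the (E)-methyl group of the terminal, most electron-rich trisubstituted alkene and so gives the (E)-allylic alcohol whose carbon ends as the carboxyl group.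

Step 12
Reactants: 21 12-hydroxyfarnesyl acetate
Product: 22 (2E,6E,10E)-12-(tert-butyldimethylsilyloxy)-3,7,11-trimethyldodeca-2,6,10-trien-1-yl acetate
Conditions: TBSCl, imidazole, CH2Cl2, rt
Reagents that add atoms: tert-butyldimethylsilyl chloride, CC(C)(C)[Si](C)(C)Cl
Why: Silylation of the primary allylic alcohol; the silyl ether is chosen because it should survive the carbanion coupling and the sodium amalgam step.

Step 13
Reactants: 22 silyloxy farnesyl acetate
Product: 23 (2E,6E,10E)-12-(tert-butyldimethylsilyloxy)-3,7,11-trimethyldodeca-2,6,10-trien-1-ol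
Conditions: K2CO3, MeOH, rt
Reagents that add atoms: none
Why: Base-catalysed methanolysis (transesterification) removes the acetate and leaves the silyl ether and the alkenes untouched.

Step 14
Reactants: 23 silyloxy farnesol
Product: 24 (2E,6E,10E)-1-bromo-12-(tert-butyldimethylsilyloxy)-3,7,11-trimethyldodeca-2,6,10-triene
Conditions: CBr4, PPh3, CH2Cl2, −20 → 0 °C
Reagents that add atoms: carbon tetrabromide, BrC(Br)(Br)Br
Why: Appel reaction; SN2 displacement of the oxyphosphonium ion at the primary allylic carbon gives the bromide with the (E)-alkenes unchanged.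

Step 15
Reactants: 18 8α-hydroxy C11 phenyl sulfone; 24 allylic bromide
Product: 26 C11-alkylated phenyl sulfone carrying the (13E,17E,21E)-C12–C22 chain with terminal CH2OTBS (C11 epimers), via dilithio dianion 25 (not isolated)
Conditions: n-BuLi (2.2 equiv), THF, −78 → −40 °C; 24, DMPU, −78 → −20 °C; aq. NH4Cl
Reagents that add atoms: none
Why: Alkylation of the α-sulfonyl carbanion at C11 with the primary allylic bromide (SN2) forms C11–C12 with the alkene geometry retained; the C8 lithium alkoxide is a bystander and the new C11 stereocentre is removed in the next step.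

Step 16
Reactants: 26 C11-alkylated phenyl sulfone
Product: 27 desulfonylated bis-silyl ether (3α-OTBS, 8α-OH, terminal CH2OTBS)
Conditions: Na(Hg) (6% Na), Na2HPO4, MeOH–THF, −20 → 0 °C
Reagents that add atoms: none
Why: Reductive desulfonylation by single-electron transfer from sodium amalgam cleaves the C11–S bond and methanol protonates the carbanion; isolated trisubstituted alkenes, silyl ethers and the tertiary alcohol are inert.

Step 17
Reactants: 27 bis-silyl ether
Product: 28 triol (3α-OH, 8α-OH, terminal (E)-allylic CH2OH)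
Conditions: Bu4NF, THF, rt → 50 °C
Reagents that add atoms: none
Why: Fluoride-mediated cleavage of both silyl ethers, driven by Si–F bond formation; no stereocentre is affected.

Step 18
Reactants: 28 triol
Product: 29 3-oxo-8α-hydroxy (21E)-enal
Conditions: Dess–Martin periodinane, NaHCO3, CH2Cl2, 0 °C → rt
Reagents that add atoms: none
Why: Dess–Martin oxidation converts the secondary C3 alcohol into the ketone and the primary allylic alcohol into the (E)-enal in one operation; the tertiary C8 alcohol cannot be oxidised and C5 is not α to the new ketone.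

Step 19
Reactants: 29 keto enal
Product: 30 myrrhanone B, (5S,8R,9R,10S,13E,17E,21E)
Conditions: NaClO2, NaH2PO4, 2-methyl-2-butene, t-BuOH–H2O, rt
Reagents that add atoms: sodium chlorite, [Na+].[O-]Cl=O
Why: Pinnick oxidation of the α,β-unsaturated aldehyde to the acid; the hypochlorite scavenger protects the trisubstituted alkenes and the enal geometry is retained.

Compound list
1 | 6-methoxy-2-tetralone | O=C1CCc2cc(OC)ccc2C1 | starting material
2 | methyl iodide | CI | starting material
3 | 6-methoxy-1,1-dimethyl-3,4-dihydronaphthalen-2(1H)-one | COc1ccc2c(c1)CCC(=O)C2(C)C | intermediate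
4 | (R)-6-methoxy-1,1-dimethyl-1,2,3,4-tetrahydronaphthalen-2-ol | COc1ccc2c(c1)CC[C@@H](O)C2(C)C | intermediate
5 | (R)-6-methoxy-1,1-dimethyl-1,2,3,4,5,8-hexahydronaphthalen-2-ol (enol ether diene) | COC1=CCC2=C(C1)CC[C@@H](O)C2(C)C | intermediate (not isolated)
6 | (R)-6-hydroxy-5,5-dimethyl-3,4,5,6,7,8-hexahydronaphthalen-2(1H)-one (β,γ-enone, C5=C10) | O=C1CCC2=C(C1)CC[C@@H](O)C2(C)C | intermediate (not isolated)
7 | (4aS,6R)-6-hydroxy-5,5-dimethyl-4,4a,5,6,7,8-hexahydronaphthalen-2(3H)-one (3R,5S in target numbering; OH trans to H-5) | O=C1C=C2CC[C@@H](O)C(C)(C)[C@H]2CC1 | intermediate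
8 | (4aS,6R)-6-(tert-butyldimethylsilyloxy)-5,5-dimethyl-4,4a,5,6,7,8-hexahydronaphthalen-2(3H)-one (key-step precursor) | O=C1C=C2CC[C@@H](O[Si](C)(C)C(C)(C)C)C(C)(C)[C@H]2CC1 | intermediate
9 | lithium dimethylcuprate | [Li+].C[Cu-]C | starting material (reagent made in the flask from CuBr·SMe2 and MeLi)
10 | formaldehyde (monomer from cracked paraformaldehyde) | C=O | starting material
11 | lithium C8–C9 enolate of the cis-fused 10β-methyl decalone | [Li+].[O-]C1=C[C@@]2(C)CC[C@@H](O[Si](C)(C)C(C)(C)C)C(C)(C)[C@H]2CC1 | intermediate (not isolated)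
12 | (3R,5S,9S,10S)-3-(tert-butyldimethylsilyloxy)-9-(hydroxymethyl)-4,4,10-trimethyldecalin-8-one (cis-fused) | OC[C@@H]1[C@@]2(C)CC[C@@H](O[Si](C)(C)C(C)(C)C)C(C)(C)[C@H]2CCC1=O | intermediate
13 | 3α-(tert-butyldimethylsilyloxy)-9β-(hydroxymethyl)-4,4,10β-trimethyl-8-methylene-5β-decalin | OC[C@@H]1[C@@]2(C)CC[C@@H](O[Si](C)(C)C(C)(C)C)C(C)(C)[C@H]2CCC1=C | intermediate
14 | C11 phenyl sulfide of 13 (9β-CH2SPh) | c1ccccc1SC[C@@H]1[C@@]2(C)CC[C@@H](O[Si](C)(C)C(C)(C)C)C(C)(C)[C@H]2CCC1=C | intermediate
15 | C11 phenyl sulfoxide (sulfur epimers) | O=S(c1ccccc1)C[C@@H]1[C@@]2(C)CC[C@@H](O[Si](C)(C)C(C)(C)C)C(C)(C)[C@H]2CCC1=C | intermediate (not isolated)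
16 | C11 phenyl sulfone with C8=C17 | O=S(=O)(c1ccccc1)C[C@@H]1[C@@]2(C)CC[C@@H](O[Si](C)(C)C(C)(C)C)C(C)(C)[C@H]2CCC1=C | intermediate (not isolated)
17 | 8α,17-epoxy C11 phenyl sulfone | O=S(=O)(c1ccccc1)C[C@@H]1[C@@]2(C)CC[C@@H](O[Si](C)(C)C(C)(C)C)C(C)(C)[C@H]2CC[C@@]1(C3)O3 | intermediate
18 | 8α-hydroxy-8β-methyl C11 phenyl sulfone | O=S(=O)(c1ccccc1)C[C@@H]1[C@@]2(C)CC[C@@H](O[Si](C)(C)C(C)(C)C)C(C)(C)[C@H]2CC[C@@]1(C)O | intermediate
19 | (2E,6E)-farnesol | CC(C)=CCC/C(C)=C/CC/C(C)=C/CO | starting material
20 | (2E,6E)-farnesyl acetate | CC(C)=CCC/C(C)=C/CC/C(C)=C/COC(C)=O | intermediate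
21 | (2E,6E,10E)-12-hydroxy-3,7,11-trimethyldodeca-2,6,10-trien-1-yl acetate | OC/C(C)=C/CC/C(C)=C/CC/C(C)=C/COC(C)=O | intermediate
22 | (2E,6E,10E)-12-(tert-butyldimethylsilyloxy)-3,7,11-trimethyldodeca-2,6,10-trien-1-yl acetate | CC(C)(C)[Si](C)(C)OC/C(C)=C/CC/C(C)=C/CC/C(C)=C/COC(C)=O | intermediate
23 | (2E,6E,10E)-12-(tert-butyldimethylsilyloxy)-3,7,11-trimethyldodeca-2,6,10-trien-1-ol | CC(C)(C)[Si](C)(C)OC/C(C)=C/CC/C(C)=C/CC/C(C)=C/CO | intermediate
24 | (2E,6E,10E)-1-bromo-12-(tert-butyldimethylsilyloxy)-3,7,11-trimethyldodeca-2,6,10-triene | CC(C)(C)[Si](C)(C)OC/C(C)=C/CC/C(C)=C/CC/C(C)=C/CBr | intermediate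
25 | dilithio dianion of 18 (C8 alkoxide, C11 carbanion) | [Li+].[Li+].O=S(=O)(c1ccccc1)[CH-][C@@H]1[C@@]2(C)CC[C@@H](O[Si](C)(C)C(C)(C)C)C(C)(C)[C@H]2CC[C@@]1(C)[O-] | intermediate (not isolated)
26 | C11-alkylated phenyl sulfone with the full side chain (C11 epimers) | CC(C)(C)[Si](C)(C)OC/C(C)=C/CC/C(C)=C/CC/C(C)=C/CC(S(=O)(=O)c1ccccc1)[C@@H]1[C@@]2(C)CC[C@@H](O[Si](C)(C)C(C)(C)C)C(C)(C)[C@H]2CC[C@@]1(C)O | intermediate
27 | desulfonylated bis-silyl ether | CC(C)(C)[Si](C)(C)OC/C(C)=C/CC/C(C)=C/CC/C(C)=C/CC[C@@H]1[C@@]2(C)CC[C@@H](O[Si](C)(C)C(C)(C)C)C(C)(C)[C@H]2CC[C@@]1(C)O | intermediate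
28 | triol (3α-OH, 8α-OH, terminal allylic CH2OH) | OC/C(C)=C/CC/C(C)=C/CC/C(C)=C/CC[C@@H]1[C@@]2(C)CC[C@@H](O)C(C)(C)[C@H]2CC[C@@]1(C)O | intermediate
29 | 3-oxo-8α-hydroxy (21E)-enal | O=C/C(C)=C/CC/C(C)=C/CC/C(C)=C/CC[C@@H]1[C@@]2(C)CCC(=O)C(C)(C)[C@H]2CC[C@@]1(C)O | intermediate
30 | myrrhanone B, (5S,8R,9R,10S,13E,17E,21E) | C/C(=C\CC/C(C)=C/CC[C@@H]1[C@@]2(C)CCC(=O)C(C)(C)[C@H]2CC[C@@]1(C)O)CC/C=C(\C)C(=O)O | target

Total step count: 19. Longest linear sequence: 14 steps (steps 1–9 and 15–19); the side-chain bromide takes 5 steps (10–14).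

Steps most likely to fail

1. Step 5. The conjugate addition may be slow at the fully substituted C10. The enolate may be lost by proton transfer, formaldehyde may oligomerise, hydroxymethylation may occur twice, or the aldol may dehydrate to the α-methylene ketone. Facial control at C9 may be incomplete. The fallback sets out from 8 and separates the two bond formations. Me2CuLi with Me3SiCl (THF, −78 °C) accelerates the 1,4-addition and should give the isolable C8 trimethylsilyl enol ether F1. F1 is then hydroxymethylated by a Mukaiyama aldol reaction with aqueous formaldehyde and Yb(OTf)3 (cat.) in THF–water, and the route is rejoined at 12.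

2. Step 3. The thermodynamic bias at C5 may be weak, because an equatorial hydroxyl next to the gem-dimethyl group is only modestly favoured over the axial one. Much C5 epimer may then remain and co-elute, and once C3 is oxidised this would lower the enantiomeric purity of the ring system. The fallback sets out from crude 7 (mixture of C5 epimers) and replaces thermodynamic control by physical separation. Acylation with 4-nitrobenzoyl chloride (pyridine, DMAP) and crystallisation should give the (3R,5S) 4-nitrobenzoate F2. Brief methanolysis (K2CO3, MeOH, 0 °C), which should outpace γ-deprotonation of the enone, comes back to 7. The mother liquor, after hydrolysis, is returned to the acid equilibration.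

3. Step 8. Epoxidation may show poor or reversed facial selectivity if the flexible cis-decalin reacts through its ring-flipped chair, in which C1 screens the α face of C8.

Further compounds
F1 | step 5 | 8-(trimethylsilyloxy)-3α-(tert-butyldimethylsilyloxy)-4,4,10β-trimethyl-5β-octal-8-ene (silyl enol ether) | C[Si](C)(C)OC1=C[C@@]2(C)CC[C@@H](O[Si](C)(C)C(C)(C)C)C(C)(C)[C@H]2CC1
F2 | step 3 | (3R,5S) 4-nitrobenzoate of 7 | O=C1C=C2CC[C@@H](OC(=O)c3ccc(cc3)[N+](=O)[O-])C(C)(C)[C@H]2CC1
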